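**Retrosynthetic overview**
1. Target 14 ⇒ bisphenol tetrahydrofuran 9 + 2 × (S)-α-chloroketone 12. Two SN2 etherifications (inversion) and a double Felkin–Anh ketone reduction put on the two threo 8-O-4′ arms last.
2. The tetrahydrofuran (the only ring made; aryl rings are bought) is closed as the lignan is thought to arise: an 8–8′-linked C6C3 dimer, electrophilic at C7 and C7′, takes up one water and closes the 7-O-7′ bond. It is run as a double SN2 on C2-symmetric bis-mesylate 6, not through quinone methides, because quinone methide closure puts each aryl trans to its neighbouring methyl and the target needs both cis.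
3. 6 ⇐ anti,anti-diol 5 ⇐ 8–8′ diketone 4, from oxidative dimerization of the enolate of tosylated propiovanillone 2 (the ketone-level version of the radical 8–8′ coupling).
4. Reduction of racemic threo-4 with the CBS catalyst creates the carbinol centres and selects the (2S,3S) enantiomer.

Assumption: 1, 10, 11 and all reagents are bought; racemic 4 is drawn as its (2S,3S) enantiomer, the one carried forward.

**Route**

Step 1
Reactants: 1 1-(4-hydroxy-3-methoxyphenyl)propan-1-one (propiovanillone)
Product: 2 2-methoxy-4-propanoylphenyl 4-methylbenzenesulfonate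
Conditions: TsCl, Et3N, 4-(dimethylamino)pyridine (cat.), CH2Cl2, 0 °C to rt
Reagents that add atoms: 4-methylbenzenesulfonyl chloride (TsCl), Cc1ccc(cc1)S(Cl)(=O)=O
Why: Phenol sulfonylation; the tosylate protects the phenol for the enolate step and, being electron-withdrawing, later keeps the benzylic carbons from ionizing to quinone-methide-type cations (no stereocenter formed).

Step 2
Reactants: 2 2-methoxy-4-propanoylphenyl 4-methylbenzenesulfonate (two molecules)
Product: 4 racemic threo (2S*,3S*)-1,4-bis[3-methoxy-4-(tosyloxy)phenyl]-2,3-dimethylbutane-1,4-dione, via lithium enolate 3 (not isolated)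
Conditions: LiN(SiMe3)2, THF, −78 °C; then CuCl2, DMF, −78 to −40 °C; threo racemate separated from the meso isomer by crystallization/chromatography
Reagents that add atoms: none
Why: CuCl2-mediated oxidative homocoupling of a lithium enolate (Saegusa-type dimerization) forms the 8–8′ bond; the C2/C3 relationship is not controlled (threo racemate and meso about 1:1), so the threo racemate is isolated and the meso isomer can be re-equilibrated with base.

Step 3
Reactants: 4 racemic threo diketone
Product: 5 (1S,2S,3S,4S)-1,4-bis[3-methoxy-4-(tosyloxy)phenyl]-2,3-dimethylbutane-1,4-diol (anti,anti)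
Conditions: the appropriate enantiomer of Me-CBS oxazaborolidine [1-methyl-3,3-diphenyltetrahydro-1H,3H-pyrrolo[1,2-c][1,3,2]oxazaborole] (0.3 equiv), BH3·SMe2, THF, −20 to 0 °C; MeOH quench; chromatography, then recrystallization
Reagents that add atoms: none
Why: Corey–Bakshi–Shibata reduction, in which the hand of the catalyst is chosen so that it makes (S)-carbinols; for the (2S,3S) enantiomer this coincides with Felkin–Anh attack and gives the anti,anti diol, the (2R,3R) enantiomer is mismatched and goes mainly to the separable syn,syn diastereomer, and the enantiomer of 5 would need two catalyst-opposed reductions (Horeau-type amplification), so C1/C4 are created and the C2/C3 absolute configuration is selected here.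

Step 4
Reactants: 5 (1S,2S,3S,4S)-diol
Product: 8 (2R,3S,4S,5R)-2,5-bis[3-methoxy-4-(tosyloxy)phenyl]-3,4-dimethyloxolane, via bis-mesylate 6 (not isolated), via hydroxy mesylate 7 (not isolated)
Conditions: Ms2O, Et3N, CH2Cl2, −30 °C; then KHCO3, H2O/acetone (1:4), 0 to 35 °C
Reagents that add atoms: methanesulfonic anhydride, CS(=O)(=O)OS(C)(=O)=O (mesyl groups of 6 and 7 only); water, O (ring oxygen of 8)
Why: Proposed new method: formal insertion of water with double inversion. Exhaustive mesylation at −30 °C (chloride-free, so no halide exchange) gives C2-symmetric 6; the tosyloxy (σp about +0.3) and meta-methoxy groups make the aryl rings too electron-poor to ionize, so water/hydrogencarbonate attacks one mesylate from the rear (1S → 1R, giving 7), and the new hydroxyl displaces the second mesylate in a 5-exo-tet Williamson closure (4S → 4R); both aryl groups therefore end cis to their neighbouring methyl groups while the methyl-bearing carbons are untouched. Closest known reactions: double SN2 ring closures of 1,4-diarylbutane-1,4-diol bis-mesylates and cyclic sulfates with amines, sulfide or phosphides, and solvolytic inversion of electron-poor 1-arylethyl sulfonates.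

Step 5
Reactants: 8 tetrahydrofuran bis-tosylate
Product: 9 4,4′-[(2R,3S,4S,5R)-3,4-dimethyloxolane-2,5-diyl]bis(2-methoxyphenol)
Conditions: KOH, H2O/1,4-dioxane, 70 °C; then dilute HCl to pH 6
Reagents that add atoms: none
Why: Hydroxide cleaves the aryl sulfonates at sulfur (S–O cleavage); the benzylic ether centres are not acidic and phenoxide-driven ring opening needs far higher temperature, so the cis,trans,cis ring is kept.

Step 6
Reactants: 10 1,2-dimethoxybenzene (veratrole); 11 (S)-2-chloropropanoyl chloride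
Product: 12 (S)-2-chloro-1-(3,4-dimethoxyphenyl)propan-1-one
Conditions: AlCl3, CH2Cl2, −10 to 0 °C
Reagents that add atoms: none
Why: Friedel–Crafts acylation para to a methoxy group; the stereocenter of 11 is not a reacting centre and this acid chloride is known to acylate arenes at low temperature without racemization.

Step 7
Reactants: 9 bisphenol; 12 (S)-α-chloroketone (2.3 equiv)
Product: 13 (2R,2′R)-2,2′-{[(2R,3S,4S,5R)-3,4-dimethyloxolane-2,5-diyl]bis[(2-methoxy-4,1-phenylene)oxy]}bis[1-(3,4-dimethoxyphenyl)propan-1-one]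
Conditions: K2CO3, acetone, rt to 40 °C
Reagents that add atoms: none
Why: Double Williamson SN2 displacement of the α-keto chloride by phenoxide with inversion, (S) → (R); KCl precipitates from acetone, which suppresses the chloride exchange that would racemize 12.

Step 8
Reactants: 13 bis-ketone
Product: 14 (1R,1′R,2R,2′R)-2,2′-{[(2R,3S,4S,5R)-3,4-dimethyloxolane-2,5-diyl]bis[(2-methoxy-4,1-phenylene)oxy]}bis[1-(3,4-dimethoxyphenyl)propan-1-ol] (target)
Conditions: Bu4NBH4, CH2Cl2/MeOH, −40 to 0 °C
Reagents that add atoms: none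
Why: Borohydride reduction under polar Felkin–Anh control (aryloxy group anti to the incoming hydride) gives the threo (1R,2R) alcohol at both ends; the quaternary ammonium counter-ion avoids the metal chelation that favours erythro isomers.

**Compound list**

1 | 1-(4-hydroxy-3-methoxyphenyl)propan-1-one | CCC(=O)c1ccc(O)c(OC)c1 | starting material
2 | 2-methoxy-4-propanoylphenyl 4-methylbenzenesulfonate | CCC(=O)c1ccc(OS(=O)(=O)c2ccc(C)cc2)c(OC)c1 | intermediate
3 | lithium (Z)-1-[3-methoxy-4-(tosyloxy)phenyl]prop-1-en-1-olate | [Li+].C/C=C(\[O-])c1ccc(OS(=O)(=O)c2ccc(C)cc2)c(OC)c1 | intermediate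
4 | racemic threo (2S*,3S*)-1,4-bis[3-methoxy-4-(tosyloxy)phenyl]-2,3-dimethylbutane-1,4-dione (2S,3S enantiomer drawn) | COc1cc(ccc1OS(=O)(=O)c2ccc(C)cc2)C(=O)[C@@H](C)[C@H](C)C(=O)c3ccc(OS(=O)(=O)c4ccc(C)cc4)c(OC)c3 | intermediate
5 | (1S,2S,3S,4S)-1,4-bis[3-methoxy-4-(tosyloxy)phenyl]-2,3-dimethylbutane-1,4-diol | COc1cc(ccc1OS(=O)(=O)c2ccc(C)cc2)[C@@H](O)[C@@H](C)[C@H](C)[C@H](O)c3ccc(OS(=O)(=O)c4ccc(C)cc4)c(OC)c3 | intermediate
6 | (1S,2S,3S,4S)-1,4-bis[3-methoxy-4-(tosyloxy)phenyl]-2,3-dimethylbutane-1,4-diyl dimethanesulfonate | COc1cc(ccc1OS(=O)(=O)c2ccc(C)cc2)[C@@H](OS(C)(=O)=O)[C@@H](C)[C@H](C)[C@H](OS(C)(=O)=O)c3ccc(OS(=O)(=O)c4ccc(C)cc4)c(OC)c3 | intermediate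
7 | (1S,2S,3S,4R)-4-hydroxy-1,4-bis[3-methoxy-4-(tosyloxy)phenyl]-2,3-dimethylbutyl methanesulfonate | COc1cc(ccc1OS(=O)(=O)c2ccc(C)cc2)[C@H](O)[C@@H](C)[C@H](C)[C@H](OS(C)(=O)=O)c3ccc(OS(=O)(=O)c4ccc(C)cc4)c(OC)c3 | intermediate
8 | (2R,3S,4S,5R)-2,5-bis[3-methoxy-4-(tosyloxy)phenyl]-3,4-dimethyloxolane | Cc1ccc(cc1)S(=O)(=O)Oc2ccc(cc2OC)[C@@H]3O[C@@H](c4ccc(OS(=O)(=O)c5ccc(C)cc5)c(OC)c4)[C@@H](C)[C@@H]3C | intermediate
9 | 4,4′-[(2R,3S,4S,5R)-3,4-dimethyloxolane-2,5-diyl]bis(2-methoxyphenol) | Oc1ccc(cc1OC)[C@@H]2O[C@@H](c3ccc(O)c(OC)c3)[C@@H](C)[C@@H]2C | intermediate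
10 | 1,2-dimethoxybenzene | COc1ccccc1OC | starting material
11 | (S)-2-chloropropanoyl chloride | C[C@H](Cl)C(Cl)=O | starting material
12 | (S)-2-chloro-1-(3,4-dimethoxyphenyl)propan-1-one | C[C@H](Cl)C(=O)c1ccc(OC)c(OC)c1 | intermediate
13 | bis-(R)-α-aryloxy ketone of the (2R,3S,4S,5R)-tetrahydrofuran | COc1ccc(C(=O)[C@@H](C)Oc2ccc([C@@H]3O[C@@H](c4ccc(O[C@H](C)C(=O)c5ccc(OC)c(OC)c5)c(OC)c4)[C@@H](C)[C@@H]3C)cc2OC)cc1OC | intermediate
14 | CNP0116650.3 | COc1ccc([C@@H](O)[C@@H](C)Oc2ccc([C@@H]3O[C@@H](c4ccc(O[C@H](C)[C@H](O)c5ccc(OC)c(OC)c5)c(OC)c4)[C@@H](C)[C@@H]3C)cc2OC)cc1OC | target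

**Step count and risk**

Total steps: 8. Longest linear sequence: 7 (1 → 2 → 4 → 5 → 8 → 9 → 13 → 14); step 6 is the side branch.

The step most likely to fail is the water insertion of step 4. Elimination to styrenes, partial ionization, or ring closure at the mono-mesylate stage would each give the wrong ring isomer. The fallback sets out from 5 and returns at 8 through a cyclic sulfate relay. SOCl2/Et3N gives cyclic sulfite F3, and RuCl3 (cat.)/NaIO4 oxidizes it to cyclic sulfate F4, the substrate type used for double inversion at both benzylic carbons in 2,5-diarylphospholane synthesis. Ammonium benzoate opens F4 once with inversion to benzoate sulfate F5, whose monosulfate anion cannot be attacked a second time. K2CO3/MeOH then removes the benzoate, and the alkoxide displaces the sulfate with inversion to give 8.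

Second is the reduction of step 3. If catalyst control in the mismatched enantiomer is weak, the enantiomeric purity of 5 suffers. The fallback sets out from 4 and returns at 5. K[BH(s-Bu)3] in THF at −78 °C (Felkin–Anh at both ketones) gives racemic anti,anti-diol F1. Esterification with (S)-2-methoxy-2-phenylacetic acid (DCC, DMAP) gives two diastereomeric bis-esters, from which bis-(S)-O-methylmandelate F2 of the (1S,2S,3S,4S) diol is separated by chromatography or crystallization. LiOH in THF/H2O cleaves F2 to 5.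

Third is the etherification of step 7, where enolization or chloride exchange could erode the configuration of 12 or 13. The fallback sets out from 9 and returns at 13. Mitsunobu etherification of 9 with (S)-2-hydroxy-N-methoxy-N-methylpropanamide (PPh3, DIAD, THF; clean inversion, as with lactate esters) gives bis-Weinreb amide F6. Addition of 3,4-dimethoxyphenylmagnesium bromide (THF, −20 to 0 °C) then gives 13.

**Further compounds**

F1 | step 3 | racemic (1S*,2S*,3S*,4S*)-1,4-bis[3-methoxy-4-(tosyloxy)phenyl]-2,3-dimethylbutane-1,4-diol (one enantiomer drawn) | COc1cc(ccc1OS(=O)(=O)c2ccc(C)cc2)[C@@H](O)[C@@H](C)[C@H](C)[C@H](O)c3ccc(OS(=O)(=O)c4ccc(C)cc4)c(OC)c3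
F2 | step 3 | bis[(S)-2-methoxy-2-phenylacetate] of the (1S,2S,3S,4S)-diol | COc1cc(ccc1OS(=O)(=O)c2ccc(C)cc2)[C@@H](OC(=O)[C@@H](OC)c3ccccc3)[C@@H](C)[C@H](C)[C@H](OC(=O)[C@@H](OC)c4ccccc4)c5ccc(OS(=O)(=O)c6ccc(C)cc6)c(OC)c5
F3 | step 4 | (4S,5S,6S,7S)-4,7-bis[3-methoxy-4-(tosyloxy)phenyl]-5,6-dimethyl-1,3,2-dioxathiepane 2-oxide (cyclic sulfite) | COc1cc(ccc1OS(=O)(=O)c2ccc(C)cc2)[C@H]3OS(=O)O[C@H](c4ccc(OS(=O)(=O)c5ccc(C)cc5)c(OC)c4)[C@@H](C)[C@@H]3C
F4 | step 4 | (4S,5S,6S,7S)-4,7-bis[3-methoxy-4-(tosyloxy)phenyl]-5,6-dimethyl-1,3,2-dioxathiepane 2,2-dioxide (cyclic sulfate) | COc1cc(ccc1OS(=O)(=O)c2ccc(C)cc2)[C@H]3OS(=O)(=O)O[C@H](c4ccc(OS(=O)(=O)c5ccc(C)cc5)c(OC)c4)[C@@H](C)[C@@H]3C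
F5 | step 4 | ammonium (1S,2S,3S,4R)-4-(benzoyloxy)-1,4-bis[3-methoxy-4-(tosyloxy)phenyl]-2,3-dimethylbutyl sulfate | COc1cc(ccc1OS(=O)(=O)c2ccc(C)cc2)[C@H](OC(=O)c3ccccc3)[C@@H](C)[C@H](C)[C@H](OS(=O)(=O)[O-])c4ccc(OS(=O)(=O)c5ccc(C)cc5)c(OC)c4.[NH4+]
F6 | step 7 | (2R,2′R)-2,2′-{[(2R,3S,4S,5R)-3,4-dimethyloxolane-2,5-diyl]bis[(2-methoxy-4,1-phenylene)oxy]}bis(N-methoxy-N-methylpropanamide) | CON(C)C(=O)[C@@H](C)Oc1ccc(cc1OC)[C@@H]2O[C@@H](c3ccc(O[C@H](C)C(=O)N(C)OC)c(OC)c3)[C@@H](C)[C@@H]2C
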